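**Retrosynthetic overview**

1. Rings form in the order B, then A; chain carbons are numbered C1–C15 as in geranyllinalool (ring A = C1–C6, ring B = O plus C11–C15).
2. Ring B disconnection (C15–O and C14–Br, 6-endo bromoetherification): (R)-linalool 1 → bromo-oxane 2; C9 is added by cross-metathesis with vinylboronate 3 → alkenylboronate 4.
3. C8–C9 disconnection (Suzuki allyl–alkenyl coupling): geranyl acetate 5 → alcohol 6 → allylic bromide 7; then 4 + 7 → acetate 8 → trienol 9 with the skipped 6,9-diene.
4. C2–Br / C3–O disconnection: Sharpless epoxide 10 of 9, opened at C2 by bromide → anti bromohydrin 11.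
5. Ring A disconnection (C1–C6, last and key step): the C1/C2 bromonium ion made from triflate 12 is captured by the 6,7-alkene through a chair; loss of H-8 gives the E,E-diene of target 13.

Assumption: the biogenesis is taken to be two bromonium-triggered closures of an 11-hydroxygeranyllinalool-type chain, the 14,15-bromonium ion being captured by the C11 oxygen (ring B) and the 1,2-bromonium ion by the 6,7-alkene (ring A); this fits the all-equatorial Br/Me/side chain and axial OH of ring A.

**Route**

Step 1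
Reactants: 1 (R)-linalool, (3R)-3,7-dimethylocta-1,6-dien-3-ol
Product: 2 (3S,6R)-3-bromo-6-ethenyl-2,2,6-trimethyloxane (Br trans to the vinyl group)
Conditions: NBS (1.1 equiv), HFIP, 0 °C; silica gel chromatography
Reagents that add atoms: N-bromosuccinimide, O=C1CCC(=O)N1Br
Why: Biomimetic bromoetherification: Br+ adds to the electron-rich trisubstituted alkene (the vinyl group is inert) and the tertiary hydroxyl opens the bromonium ion at the tertiary carbon in the 6-endo (Markovnikov) mode that the ionising solvent favours; C6 (R) comes unchanged from 1, while the new C3 centre forms with little selectivity (about 1:1 expected), so the (3S,6R) isomer is separated from its C3 epimer and the minor 5-exo oxolanes.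

Step 2
Reactants: 2 (3S,6R)-3-bromo-6-ethenyl-2,2,6-trimethyloxane; 3 vinylboronic acid pinacol ester, 2-ethenyl-4,4,5,5-tetramethyl-1,3,2-dioxaborolane
Product: 4 2-[(E)-2-[(2R,5S)-5-bromo-2,6,6-trimethyloxan-2-yl]ethenyl]-4,4,5,5-tetramethyl-1,3,2-dioxaborolane
Conditions: 3 (3 equiv), second-generation Hoveyda–Grubbs catalyst RuCl2(=CH–C6H4-2-OiPr)(SIMes) (5 mol %), CH2Cl2, 40 °C
Reagents that add atoms: vinylboronic acid pinacol ester 3, C=CB1OC(C)(C)C(C)(C)O1
Why: Olefin cross-metathesis: 2 has a single alkene whose quaternary neighbour suppresses homodimerisation, so excess vinylboronate gives the E-alkenylboronate with loss of ethene and without touching a stereocentre.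

Step 3
Reactants: 5 geranyl acetate, (2E)-3,7-dimethylocta-2,6-dien-1-yl acetate
Product: 6 (2E,6E)-8-hydroxy-3,7-dimethylocta-2,6-dien-1-yl acetate
Conditions: SeO2 (0.2 equiv), t-BuOOH (3 equiv), CH2Cl2, 23 °C
Reagents that add atoms: selenium dioxide (oxygen carrier), O=[Se]=O; tert-butyl hydroperoxide (terminal oxidant), CC(C)(C)OO
Why: Selenium dioxide allylic oxidation (ene reaction, then [2,3]-sigmatropic shift) attacks the more electron-rich 6,7-alkene at its E-methyl group, the 2,3-alkene being deactivated by the allylic acetate, and keeps the 6E geometry.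

Step 4
Reactants: 6 (2E,6E)-8-hydroxy-3,7-dimethylocta-2,6-dien-1-yl acetate
Product: 7 (2E,6E)-8-bromo-3,7-dimethylocta-2,6-dien-1-yl acetate
Conditions: CBr4, PPh3, CH2Cl2, 0 °C
Reagents that add atoms: carbon tetrabromide, BrC(Br)(Br)Br
Why: Appel reaction: bromide displaces the alkoxyphosphonium group at the primary allylic carbon by SN2, so neither allylic transposition nor E/Z scrambling occurs.

Step 5
Reactants: 4 alkenylboronate (as above); 7 (2E,6E)-8-bromo-3,7-dimethylocta-2,6-dien-1-yl acetate
Product: 9 (2E,6E,9E)-10-[(2R,5S)-5-bromo-2,6,6-trimethyloxan-2-yl]-3,7-dimethyldeca-2,6,9-trien-1-ol, via trienyl acetate 8 (not isolated)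
Conditions: Pd(PPh3)4 (5 mol %), K3PO4 (3 equiv), THF/H2O, 40 °C; then MeOH, K2CO3, 23 °C
Reagents that add atoms: none
Why: Suzuki–Miyaura allyl–alkenyl coupling: zerovalent palladium ionises the allylic bromide much faster than the allylic acetate or the hindered secondary alkyl bromide, the alkenyl group is delivered to the unsubstituted allyl terminus C8 with retention of both alkene geometries, and mild methanolysis then frees the C1 alcohol without disturbing the oxane bromide.

Step 6
Reactants: 9 (2E,6E,9E)-10-[(2R,5S)-5-bromo-2,6,6-trimethyloxan-2-yl]-3,7-dimethyldeca-2,6,9-trien-1-ol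
Product: 10 [(2R,3R)-3-{(3E,6E)-7-[(2R,5S)-5-bromo-2,6,6-trimethyloxan-2-yl]-4-methylhepta-3,6-dien-1-yl}-3-methyloxiran-2-yl]methanol
Conditions: Ti(OiPr)4 (10 mol %), D-(−)-diethyl tartrate (12 mol %), t-BuOOH (2 equiv), 4 Å MS, CH2Cl2, −20 °C
Reagents that add atoms: tert-butyl hydroperoxide, CC(C)(C)OO
Why: Sharpless asymmetric epoxidation: the titanium tartrate catalyst epoxidises only the allylic alcohol alkene, and D-(−)-diethyl tartrate gives the (2R,3R)-epoxide under reagent control (the opposite sense to the 2S,3S epoxide that L-(+)-tartrate gives with geraniol), which fixes C3 (R).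

Step 7
Reactants: 10 (2R,3R)-epoxy alcohol (as above)
Product: 11 (2S,3R,6E,9E)-2-bromo-10-[(2R,5S)-5-bromo-2,6,6-trimethyloxan-2-yl]-3,7-dimethyldeca-6,9-diene-1,3-diol
Conditions: Li2NiBr4 (2 equiv, stock solution in THF), THF, 0 → 23 °C; then H2O
Reagents that add atoms: dilithium tetrabromonickelate, [Li+].[Li+].[Ni+2].[Br-].[Br-].[Br-].[Br-]
Why: Regioselective SN2 opening of the trisubstituted epoxide: the soft bromide can only attack the secondary carbon C2, with inversion (2R to 2S), while the tertiary C3–O bond stays intact, so the anti bromohydrin with the target's C2/C3 configuration results.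

Step 8
Reactants: 11 (2S,3R)-bromo diol (as above)
Product: 13 (1R,2S,4S)-2-bromo-4-[(2E,4E)-5-[(2R,5S)-5-bromo-2,6,6-trimethyloxan-2-yl]penta-2,4-dien-2-yl]-1-methylcyclohexan-1-ol (target), via primary triflate 12 (not isolated)
Conditions: Tf2O (1.0 equiv), 2,6-di-tert-butyl-4-methylpyridine (3 equiv), CH2Cl2, −78 °C; then HFIP, −78 → 0 °C; Et3N quench
Reagents that add atoms: trifluoromethanesulfonic anhydride (its atoms stay only in intermediate 12), O=S(=O)(OS(=O)(=O)C(F)(F)F)C(F)(F)F
Why: Proposed new method: the primary alcohol is triflated selectively at −78 °C and, in the ionising solvent, the triflate leaves with participation of the C2 bromine, which generates the C1/C2 bromonium ion of the biosynthesis at a defined site. The 6,7-alkene opens it at the primary carbon C1 (6-ring, anti to Br) through a chair with Br, C3-methyl and the developing side chain equatorial and the C3 hydroxyl axial, so C2 (S) is retained and C6 (S) is set. The tertiary C7 cation then loses the doubly allylic H-8 to the hindered base to give the conjugated diene, 7E being favoured by allylic strain. The closest known reaction types are the stereospecific generation and alkene capture of bromonium ions from bromohydrin derivatives and the π-route solvolysis of 5-hexenyl sulfonates.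

**Compound list**

1 | (R)-linalool, (3R)-3,7-dimethylocta-1,6-dien-3-ol | C=C[C@](C)(O)CCC=C(C)C | starting material
2 | (3S,6R)-3-bromo-6-ethenyl-2,2,6-trimethyloxane | C=C[C@@]1(C)CC[C@H](Br)C(C)(C)O1 | intermediate
3 | 2-ethenyl-4,4,5,5-tetramethyl-1,3,2-dioxaborolane | C=CB1OC(C)(C)C(C)(C)O1 | starting material
4 | 2-[(E)-2-[(2R,5S)-5-bromo-2,6,6-trimethyloxan-2-yl]ethenyl]-4,4,5,5-tetramethyl-1,3,2-dioxaborolane | CC1(C)OB(/C=C/[C@@]2(C)CC[C@H](Br)C(C)(C)O2)OC1(C)C | intermediate
5 | geranyl acetate, (2E)-3,7-dimethylocta-2,6-dien-1-yl acetate | CC(=O)OC/C=C(\C)CCC=C(C)C | starting material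
6 | (2E,6E)-8-hydroxy-3,7-dimethylocta-2,6-dien-1-yl acetate | CC(=O)OC/C=C(\C)CC/C=C(\C)CO | intermediate
7 | (2E,6E)-8-bromo-3,7-dimethylocta-2,6-dien-1-yl acetate | CC(=O)OC/C=C(\C)CC/C=C(\C)CBr | intermediate
8 | (2E,6E,9E)-10-[(2R,5S)-5-bromo-2,6,6-trimethyloxan-2-yl]-3,7-dimethyldeca-2,6,9-trien-1-yl acetate | CC(=O)OC/C=C(\C)CC/C=C(\C)C/C=C/[C@@]1(C)CC[C@H](Br)C(C)(C)O1 | intermediate (not isolated)
9 | (2E,6E,9E)-10-[(2R,5S)-5-bromo-2,6,6-trimethyloxan-2-yl]-3,7-dimethyldeca-2,6,9-trien-1-ol | OC/C=C(\C)CC/C=C(\C)C/C=C/[C@@]1(C)CC[C@H](Br)C(C)(C)O1 | intermediate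
10 | [(2R,3R)-3-{(3E,6E)-7-[(2R,5S)-5-bromo-2,6,6-trimethyloxan-2-yl]-4-methylhepta-3,6-dien-1-yl}-3-methyloxiran-2-yl]methanol | OC[C@H]1O[C@]1(C)CC/C=C(\C)C/C=C/[C@@]2(C)CC[C@H](Br)C(C)(C)O2 | intermediate
11 | (2S,3R,6E,9E)-2-bromo-10-[(2R,5S)-5-bromo-2,6,6-trimethyloxan-2-yl]-3,7-dimethyldeca-6,9-diene-1,3-diol | OC[C@H](Br)[C@](C)(O)CC/C=C(\C)C/C=C/[C@@]1(C)CC[C@H](Br)C(C)(C)O1 | intermediate
12 | (2S,3R,6E,9E)-2-bromo-10-[(2R,5S)-5-bromo-2,6,6-trimethyloxan-2-yl]-3-hydroxy-3,7-dimethyldeca-6,9-dien-1-yl trifluoromethanesulfonate | O=S(=O)(OC[C@H](Br)[C@](C)(O)CC/C=C(\C)C/C=C/[C@@]1(C)CC[C@H](Br)C(C)(C)O1)C(F)(F)F | intermediate (not isolated)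
13 | (1R,2S,4S)-2-bromo-4-[(2E,4E)-5-[(2R,5S)-5-bromo-2,6,6-trimethyloxan-2-yl]penta-2,4-dien-2-yl]-1-methylcyclohexan-1-ol | C/C(=C\C=C\[C@@]1(C)CC[C@H](Br)C(C)(C)O1)[C@H]1CC[C@@](C)(O)[C@@H](Br)C1 | target

**Step count and risks**

Total steps: 8 (steps 5 and 8 are each run in one flask). Longest linear sequence: 6 steps (5 → 13 through steps 3–8; equally 1 → 13 through steps 1, 2, 5–8).

Most likely to fail, in this order:

Step 8 (ring A closure). The free C3 hydroxyl may capture the bromonium ion (epoxide or oxetane), the primary triflate may ionise too slowly, proton loss may give some 7Z or non-conjugated isomers, and the dienyl ether of the product is acid-sensitive. Fallback, setting out from 11: iodination of the primary alcohol (I2, PPh3, imidazole) gives (2R,3R,6E,9E)-2-bromo-10-[(2R,5S)-5-bromo-2,6,6-trimethyloxan-2-yl]-1-iodo-3,7-dimethyldeca-6,9-dien-3-ol F1. TESOTf and 2,6-lutidine mask the tertiary hydroxyl as the triethylsilyl ether of F1, F2. AgSbF6 with 2,6-di-tert-butylpyridine in MeNO2 at −30 °C abstracts the iodide, and the same bromonium ion closes ring A to the triethylsilyl ether of the target, F3. Tetrabutylammonium fluoride in THF then comes back to the route at 13.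

Step 7 (bromide opening). Bromide may attack the tertiary C3 under Lewis-acid assistance, or the opening at C2, which is deactivated by the neighbouring CH2OH, may be too slow. Fallback, setting out from 9 and passing by 10: a titanium-mediated, diol-ligand-controlled enantioselective dibromination of the allylic alcohol alkene (diethyl dibromomalonate, BrTi(OiPr)3, tartrate-derived diol ligand of the enantiomer that gives the 2S,3R adduct) gives (2S,3R,6E,9E)-2,3-dibromo-10-[(2R,5S)-5-bromo-2,6,6-trimethyloxan-2-yl]-3,7-dimethyldeca-6,9-dien-1-ol F4. Solvolysis of its tertiary bromide (Ag2CO3, aqueous acetone) runs through the C2/C3 bromonium ion, water attacks C3 with overall retention, and the route is rejoined at 11.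

Step 2 (cross-metathesis). The vinyl group on a quaternary, oxygen-bearing carbon may react too slowly with the vinylboronate. Fallback, setting out from 2: ozonolysis (O3, CH2Cl2/MeOH, −78 °C; Me2S) gives (2R,5S)-5-bromo-2,6,6-trimethyloxane-2-carbaldehyde F5. A Takai-type borylative olefination with 2-(dichloromethyl)-4,4,5,5-tetramethyl-1,3,2-dioxaborolane, CrCl2 and LiI in THF gives the E-alkenylboronate and comes back to the route at 4; C9 then comes from the dichloromethylboronate, not from 3.

**Further compounds**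

F1 | step 8 | (2R,3R,6E,9E)-2-bromo-10-[(2R,5S)-5-bromo-2,6,6-trimethyloxan-2-yl]-1-iodo-3,7-dimethyldeca-6,9-dien-3-ol | IC[C@H](Br)[C@](C)(O)CC/C=C(\C)C/C=C/[C@@]1(C)CC[C@H](Br)C(C)(C)O1
F2 | step 8 | triethylsilyl ether of F1 (at the C3 hydroxyl) | IC[C@H](Br)[C@](C)(O[Si](CC)(CC)CC)CC/C=C(\C)C/C=C/[C@@]1(C)CC[C@H](Br)C(C)(C)O1
F3 | step 8 | triethylsilyl ether of 13 (at the ring A hydroxyl) | C/C(=C\C=C\[C@@]1(C)CC[C@H](Br)C(C)(C)O1)[C@H]1CC[C@@](C)(O[Si](CC)(CC)CC)[C@@H](Br)C1
F4 | step 7 | (2S,3R,6E,9E)-2,3-dibromo-10-[(2R,5S)-5-bromo-2,6,6-trimethyloxan-2-yl]-3,7-dimethyldeca-6,9-dien-1-ol | OC[C@H](Br)[C@](C)(Br)CC/C=C(\C)C/C=C/[C@@]1(C)CC[C@H](Br)C(C)(C)O1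
F5 | step 2 | (2R,5S)-5-bromo-2,6,6-trimethyloxane-2-carbaldehyde | O=C[C@@]1(C)CC[C@H](Br)C(C)(C)O1
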